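## The problem

The target is a dibenzo[b,f]oxepine (ring A, oxepine ring C with the bridging oxygen O5, ring B) whose C10=C11 bond is also the enol-ether bond of a 2,2-dimethyl-2H-pyran (ring D: O1', C2'Me2, C3'=C4'). Ring A carries a phenol with an ortho prenyl group, and ring B a phenol para to C10. There is no stereocentre, so the task is one of connectivity and regiochemistry around a tetrasubstituted alkene. The only geometric question is the configuration of C11=C4' in an open-chain precursor of ring D, because only the Z isomer can close. Ring A is 1,2,4,5-tetrasubstituted and ring B 1,2,4-trisubstituted, so each arene must be built with its substituents in fixed positions, and three phenolic oxygens (two free, one in the ether bridge) must be told apart. The 2H-pyran is an acid-labile enol ether that can reopen by retro-6π. The prenyl group next to a phenol cyclises with acid or with electrophilic halogen, and the electron-rich phenols are oxidised easily in base. Late steps therefore exclude strong acid, electrophilic halogenation, hydrogenation and ether-cleaving Lewis acids. The feature that opens the route is the pattern at C10 and C11: each carries one aryl ring, C10 also carries O1', and C11 carries the chain C4'–C3'=C2'Me2. This is the pattern left when the C=O group of 3-methylbut-2-enal is exchanged across the triple bond of a diaryl alkyne and the resulting dienone closes through oxygen onto C2'. The oxygens of ring B, ortho and para to C10, make the two alkyne carbons electronically different in the sense this exchange needs.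

## Retrosynthesis

**Ring C and the last unmasking.** The final skeletal bond is the diaryl ether bond between O5 and the ring A carbon ortho to C11. Cutting it, after formal re-acylation of the ring A phenol (19 back to pivalate 18), gives bromophenol 17, which comes from bis-silyl ether 16 by fluoride. The neighbouring cut, O5–ring B, would place an oxygen on ring A ortho to C11, where it could trap a C10 cation as a benzofuran in the key step; bromine is inert there. The precursor loses the seven-membered ring and the conjugation that makes the tetracycle sensitive. The forward reaction must be an intramolecular Ullmann etherification that tolerates a second free phenol and a pivalate. The cis arrangement of the two arenes on C10=C11 holds OH and C–Br within bonding distance.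

**Ring D.** Ring D is opened at O1'–C2' by a retro-oxa-6π reaction: 16 becomes (Z)-dienone 15, which is related to its E isomer 14 by alkene isomerisation. The other cut, O1'–C10, would require enol ether formation from a ketone and a tertiary allylic alcohol under dehydrating acid. The electrocyclic cut needs no reagent and no leaving group. Precursor 14 has no ring between the arenes. The forward reaction must turn E into Z under conditions that spare the silyl ethers, pivalate and prenyl group, with the equilibrium on the pyran side.

**The key cut.** In 14 the C10=O and C11=C4' double bonds are cut together and exchanged for C≡C and C=O, giving diaryl alkyne 11 and 3-methylbut-2-enal 12, linked through oxetene 13. The neighbouring routes to the same enone, aldol condensation of a deoxybenzoin with 12 or olefination of a 1,2-diketone, need a separately made ketone and a dehydration or a regioselective olefination. The metathesis forms C11–C4' and C10–O in one catalytic, redox-neutral step and brings C4' in at the oxidation level of the target. The simplification is large: 11 is a linear molecule made from two arenes, and the five-carbon unit is a commercial aldehyde. The forward reaction must deliver the aldehyde carbon to C11 only. This is arranged by giving ring B two silyloxy donors and ring A an acyloxy group and a bromine.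

**The alkyne.** 11 is cut between the triple bond and ring A into aryl iodide 5 and terminal alkyne 10 (Sonogashira coupling). The other bond, alkyne–ring B, would pair an electron-rich, slowly reacting iodide with an alkyne that already contains an aryl bromide. The chosen polarity puts the iodide on the electron-poorer ring, where it reacts at room temperature and is cleanly distinguished from bromine. Both fragments are simple benzenes.

**Ring B fragment.** 10 is traced through silyl alkyne 9 to iodide 7 and ethynyltrimethylsilane 8, and 7 to 4-iodoresorcinol 6. Triisopropylsilyl is preferred to smaller silyl groups because it must survive methanolysis of the C–SiMe3 bond and two acidic steps. Its bulk and low basicity also keep the ortho oxygen out of any alkyne activation. The forward steps are a silylation, a Sonogashira coupling with no competing halide, and a selective C-desilylation.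

**Ring A fragment.** 5 is the pivalate of phenol 4. 4 is cut at the aryl–CH2 bond into 3-bromo-4-iodophenol 2 and prenyl bromide 3, and 2 at C–I into 3-bromophenol 1. Iodination comes before prenylation because electrophilic iodine would cyclise an ortho-prenylphenol. With the para position occupied by iodine and one ortho position flanked by bromine, C-alkylation of the phenoxide has one accessible site. Pivalate is chosen because it withdraws electron density from ring A in the key step and resists the amine bases of the couplings.

## Roads not taken

**Alternative 1:** The oxepine core is cut by a one-carbon ring contraction to the symmetric alkene 3,6-dimethoxy-9-methylenexanthene A1. In the forward step the trivalent iodine reagent PhI(OH)OTs in methanol adds to the exocyclic alkene, one aryl group shifts from C9 to the methylene carbon as iodobenzene leaves, and 3,7-dimethoxydibenzo[b,f]oxepin-10(11H)-one A2 results.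
- Merits: ring C and the C10 carbonyl arise in one step from a symmetric precursor, in which either aryl migration gives the same product. No chemoselective cross-coupling is needed. This road reaches the tricyclic core in fewer steps than the chosen plan.
- Weak points: A2 is only the bare core. The ring A prenyl group, the five-carbon unit at C11 and ring D are all still missing. The symmetry of A1 then becomes a liability, because the two oxygenated rings of A2 differ only through the remote ketone and a late C-prenylation ortho to one phenol has little to direct it. The two aryl methyl ethers must also be cleaved with reagents (boron halides, hot thiolates) that a prenyl group and a 2H-pyran do not survive, so they would have to be exchanged early.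
- Comparison: the chosen plan is longer to the core, but every substituent is fixed in the fragments before they meet, and the masking groups leave with fluoride and methanol.

**Alternative 2:** Three bonds are cut at once: O5–ring B, C10–C11 and O1'–C2'. The fragments are the ring A phenol A3, which carries the chain CH2–CO–CH=CMe2, and methyl 2-fluoro-4-(methoxymethoxy)benzoate A4. With Cs2CO3 the phenoxide should displace fluoride, the C11 enolate should acylate on the ester, and the diketone enol oxygen should add to the enone terminus to give pyranone A5.
- Merits: this is the most convergent of the four plans. Rings C and D form in one pot without a transition metal, and in bond economy it is better than the chosen route.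
- Weak points: the fluoride is activated only by an ortho ester and deactivated by a para alkoxy group. A3 is an ortho-hydroxybenzyl ketone that can dehydrate to a benzofuran. The seven-membered acylation competes with simpler enolate and oxa-Michael pathways. A5 also carries a carbonyl at C4' that the target lacks; its reduction and elimination on a vinylogous ester tends toward transposed enones, not a 2H-pyran. The methoxymethyl ethers would then have to be removed with acid next to an enol ether and a prenyl group.
- Comparison: the chosen plan forms fewer bonds per step, but the aldehyde carbon arrives as the future vinylic CH, so no redox correction follows.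

**Alternative 3:** Ring D is cut at O1'–C2' with a change of oxidation level. The 11-prenyl oxepinone dipivalate A6 would be treated with DDQ, which removes hydride from the allylic CH2 of the C11 prenyl group, and the alkylidene dienone would close by oxa-6π to the target's dipivalate A7.
- Merits: the step follows the probable biogenesis. The pyran closes on a locked tricycle, so no open dienone/pyran equilibrium has to be managed, and only one deprotection follows. In end-game length it is better than the chosen plan, which needs four steps after its key step.
- Weak points: A6 contains two prenyl groups, and the oxidant must choose the C11 one over the benzylic, allylic CH2 on ring A. A simple ketone offers little enol to start the hydride transfer. A6 itself requires C-prenylation of an oxepinone enolate, which tends to alkylate on oxygen, so much of the problem moves into the preparation of the precursor.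
- Comparison: the chosen plan has the longer end game but uses no oxidant, and its regiochemistry is set by the donor pattern of the arenes.

Key step: step 8

Remark: the target and all isolated intermediates are achiral; the transient oxetene 13 has one stereocentre and is racemic.

## Route

Step 1
Reactants: 1 3-bromophenol
Product: 2 3-bromo-4-iodophenol
Conditions: NIS, TsOH·H2O (cat.), MeCN, 0 °C to rt
Reagents that add atoms: N-iodosuccinimide, O=C1CCC(=O)N1I
Why: Electrophilic aromatic iodination; acid-activated NIS in acetonitrile favours the position para to a phenolic hydroxyl, so C4 (para to OH, ortho to Br) should be iodinated, and the minor ortho isomer can be removed by chromatography.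

Step 2
Reactants: 2 3-bromo-4-iodophenol; 3 1-bromo-3-methylbut-2-ene (prenyl bromide)
Product: 4 5-bromo-4-iodo-2-(3-methylbut-2-en-1-yl)phenol
Conditions: NaH, toluene, 0 °C; then 3, rt
Reagents that add atoms: none
Why: Ortho C-alkylation of a sodium phenoxide in a non-polar solvent, where the aggregated ion pair shields oxygen and delivers the allylic bromide to the ortho carbon; the para position is blocked by iodine and the ortho position between OH and Br is hindered, so the chain should enter at C6, and any O-prenyl ether can be separated.

Step 3
Reactants: 4 5-bromo-4-iodo-2-(3-methylbut-2-en-1-yl)phenol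
Product: 5 5-bromo-4-iodo-2-(3-methylbut-2-en-1-yl)phenyl pivalate
Conditions: PivCl, Et3N, DMAP (cat.), CH2Cl2, 0 °C to rt
Reagents that add atoms: pivaloyl chloride, CC(C)(C)C(=O)Cl
Why: Standard DMAP-catalysed acylation of a phenol; the pivalate is chosen because it lowers the donor strength of the ring A oxygen for step 8 and resists the amine bases of the coupling steps.

Step 4
Reactants: 6 4-iodoresorcinol (4-iodobenzene-1,3-diol)
Product: 7 4-iodo-1,3-bis(triisopropylsilyloxy)benzene
Conditions: TIPSCl, imidazole, DMF, rt to 40 °C
Reagents that add atoms: chlorotriisopropylsilane, CC(C)[Si](Cl)(C(C)C)C(C)C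
Why: Imidazole-promoted silylation of both phenols; the triisopropylsilyl ethers should withstand the basic methanol of step 6 and the acidic steps 8 and 9 and still leave with fluoride.

Step 5
Reactants: 7 4-iodo-1,3-bis(triisopropylsilyloxy)benzene; 8 ethynyltrimethylsilane
Product: 9 1-[(trimethylsilyl)ethynyl]-2,4-bis(triisopropylsilyloxy)benzene
Conditions: PdCl2(PPh3)2 (cat.), CuI (cat.), Et3N, THF, 50 °C
Reagents that add atoms: none
Why: Sonogashira coupling; the electron-rich, ortho-substituted iodide is slow in oxidative addition, but no other halide is present, so gentle heating and excess alkyne can be used freely.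

Step 6
Reactants: 9 1-[(trimethylsilyl)ethynyl]-2,4-bis(triisopropylsilyloxy)benzene
Product: 10 1-ethynyl-2,4-bis(triisopropylsilyloxy)benzene
Conditions: K2CO3 (cat.), MeOH/THF, 0 °C to rt
Reagents that add atoms: none
Why: Base-catalysed methanolysis of the C(sp)–SiMe3 bond, which is much faster than attack on the hindered aryl O–Si(iPr)3 bonds during a short exposure.

Step 7
Reactants: 5 5-bromo-4-iodo-2-(3-methylbut-2-en-1-yl)phenyl pivalate; 10 1-ethynyl-2,4-bis(triisopropylsilyloxy)benzene
Product: 11 4-{[2,4-bis(triisopropylsilyloxy)phenyl]ethynyl}-5-bromo-2-(3-methylbut-2-en-1-yl)phenyl pivalate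
Conditions: PdCl2(PPh3)2 (cat.), CuI (cat.), Et3N, THF, rt, degassed
Reagents that add atoms: none
Why: Sonogashira coupling; zerovalent palladium inserts into the C–I bond of the electron-poor ring at room temperature far faster than into the neighbouring C–Br bond, so the bromine should stay in place for step 11 and the pivalate is untouched by triethylamine.

Step 8
Reactants: 11 4-{[2,4-bis(triisopropylsilyloxy)phenyl]ethynyl}-5-bromo-2-(3-methylbut-2-en-1-yl)phenyl pivalate; 12 3-methylbut-2-enal (prenal)
Product: 14 (E)-1-[2,4-bis(triisopropylsilyloxy)phenyl]-2-[2-bromo-5-(3-methylbut-2-en-1-yl)-4-(pivaloyloxy)phenyl]-5-methylhexa-2,4-dien-1-one, via 2H-oxete 13 (not isolated)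
Conditions: AgSbF6 (10 mol %), 12 (2 equiv), ClCH2CH2Cl, 0 °C to rt
Reagents that add atoms: none
Why: AgSbF6 activates prenal and the alkyne attacks its carbonyl carbon through C11, because the vinyl cation that results at C10 is stabilised by the ortho and para silyloxy groups of ring B, whereas ring A offers only an acyloxy group and an ortho bromine. The aldehyde oxygen then bonds to C10 to give 2H-oxete 13, whose thermal conrotatory 4π opening cleaves the O–C4' bond and leaves the enone with its carbonyl on C10, so the C11–C4' and C10–O bonds are both formed. The closest known reaction type is the silver- or acid-catalysed intermolecular carbonyl–alkyne metathesis of aryl alkynes with aldehydes, which gives trisubstituted (E)-enones. No ring of the target is closed and no stereocentre is created; the E geometry follows from outward rotation of the 2-methylpropenyl group during ring opening and is reset in step 9 in any case. The selectivity needed is regiochemical (C11 and not C10 to the aldehyde carbon) and is set by the donor difference between the two rings, which is why ring A carries a pivalate and not a silyl ether. Addition at the carbonyl carbon over conjugate addition is secured by the fully substituted β-carbon of prenal, and the donor-activated alkyne should outcompete the isolated trisubstituted alkene of the prenyl group for the activated aldehyde. Benzofuran formation is not expected, because the ortho substituent of ring A is bromine and the ortho oxygen of ring B can only reach C11, which carries no positive charge; Nazarov closure onto ring B is disfavoured because the ring carbon that would have to attack lies meta to both oxygens.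

Step 9
Reactants: 14 (E)-1-[2,4-bis(triisopropylsilyloxy)phenyl]-2-[2-bromo-5-(3-methylbut-2-en-1-yl)-4-(pivaloyloxy)phenyl]-5-methylhexa-2,4-dien-1-one
Product: 16 6-[2,4-bis(triisopropylsilyloxy)phenyl]-5-[2-bromo-5-(3-methylbut-2-en-1-yl)-4-(pivaloyloxy)phenyl]-2,2-dimethyl-2H-pyran, via (Z)-dienone 15 (not isolated)
Conditions: camphor-10-sulfonic acid (10 mol %), toluene (dry), 40 °C
Reagents that add atoms: none
Why: Acid-catalysed E/Z isomerisation followed by thermal oxa-6π electrocyclisation (1-oxatriene to 2H-pyran); O-protonation gives a hydroxypentadienyl cation with charge at the tertiary C2', which lowers the rotation barrier about C11–C4', and the strained Z isomer 15 closes through oxygen onto C2'. The geminal methyl groups and the aryl group on C11 should hold the equilibrium on the pyran side, and any 16 already formed in step 8 passes through unchanged.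

Step 10
Reactants: 16 6-[2,4-bis(triisopropylsilyloxy)phenyl]-5-[2-bromo-5-(3-methylbut-2-en-1-yl)-4-(pivaloyloxy)phenyl]-2,2-dimethyl-2H-pyran
Product: 17 5-[2-bromo-5-(3-methylbut-2-en-1-yl)-4-(pivaloyloxy)phenyl]-6-(2,4-dihydroxyphenyl)-2,2-dimethyl-2H-pyran
Conditions: TBAF, AcOH, THF, 0 °C
Reagents that add atoms: none
Why: Fluoride cleavage of aryl silyl ethers; the acetic acid buffer keeps free phenoxide low, so the hindered pivalate should neither migrate nor be cleaved and the enol ether is not exposed to strong acid or base.

Step 11
Reactants: 17 5-[2-bromo-5-(3-methylbut-2-en-1-yl)-4-(pivaloyloxy)phenyl]-6-(2,4-dihydroxyphenyl)-2,2-dimethyl-2H-pyran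
Product: 18 ring A pivalate (the target with the ring A phenol as its 2,2-dimethylpropanoate)
Conditions: CuI (20 mol %), N,N-dimethylglycine (40 mol %), Cs2CO3 (3 equiv), 1,4-dioxane (dilute, degassed), 100 °C
Reagents that add atoms: none
Why: Intramolecular Ullmann diaryl ether synthesis closing the seven-membered ring C; the cis arrangement of the arenes on C10=C11 holds the ortho phenoxide of ring B next to the C–Br bond of ring A, while the para phenoxide can react only intermolecularly and is disfavoured by dilution. Any pivalate transferred or lost under these conditions is of no consequence, because step 12 removes it.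

Step 12
Reactants: 18 ring A pivalate of the target
Product: 19 target
Conditions: K2CO3, MeOH, rt, under argon; then aq. NH4Cl
Reagents that add atoms: none
Why: Base-mediated methanolysis (transesterification) of an aryl pivalate; the conditions are free of acid, electrophiles and oxidants, so the enol ether, the prenyl group and the free phenols should survive.

## Compound list

1 | 3-bromophenol | Oc1cccc(Br)c1 | starting material
2 | 3-bromo-4-iodophenol | Oc1ccc(I)c(Br)c1 | intermediate
3 | 1-bromo-3-methylbut-2-ene (prenyl bromide) | CC(C)=CCBr | starting material
4 | 5-bromo-4-iodo-2-(3-methylbut-2-en-1-yl)phenol | CC(C)=CCc1cc(I)c(Br)cc1O | intermediate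
5 | 5-bromo-4-iodo-2-(3-methylbut-2-en-1-yl)phenyl pivalate | CC(C)=CCc1cc(I)c(Br)cc1OC(=O)C(C)(C)C | intermediate
6 | 4-iodoresorcinol | Oc1ccc(I)c(O)c1 | starting material
7 | 4-iodo-1,3-bis(triisopropylsilyloxy)benzene | CC(C)[Si](Oc1ccc(I)c(O[Si](C(C)C)(C(C)C)C(C)C)c1)(C(C)C)C(C)C | intermediate
8 | ethynyltrimethylsilane | C#C[Si](C)(C)C | starting material
9 | 1-[(trimethylsilyl)ethynyl]-2,4-bis(triisopropylsilyloxy)benzene | CC(C)[Si](Oc1ccc(C#C[Si](C)(C)C)c(O[Si](C(C)C)(C(C)C)C(C)C)c1)(C(C)C)C(C)C | intermediate
10 | 1-ethynyl-2,4-bis(triisopropylsilyloxy)benzene | CC(C)[Si](Oc1ccc(C#C)c(O[Si](C(C)C)(C(C)C)C(C)C)c1)(C(C)C)C(C)C | intermediate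
11 | 4-{[2,4-bis(triisopropylsilyloxy)phenyl]ethynyl}-5-bromo-2-(3-methylbut-2-en-1-yl)phenyl pivalate | CC(C)=CCc1cc(C#Cc2ccc(O[Si](C(C)C)(C(C)C)C(C)C)cc2O[Si](C(C)C)(C(C)C)C(C)C)c(Br)cc1OC(=O)C(C)(C)C | intermediate
12 | 3-methylbut-2-enal (prenal) | CC(C)=CC=O | starting material
13 | racemic 4-[2,4-bis(triisopropylsilyloxy)phenyl]-3-[2-bromo-5-(3-methylbut-2-en-1-yl)-4-(pivaloyloxy)phenyl]-2-(2-methylprop-1-en-1-yl)-2H-oxete | CC(C)=CCc1cc(C2=C(c3ccc(O[Si](C(C)C)(C(C)C)C(C)C)cc3O[Si](C(C)C)(C(C)C)C(C)C)OC2C=C(C)C)c(Br)cc1OC(=O)C(C)(C)C | intermediate
14 | (E)-1-[2,4-bis(triisopropylsilyloxy)phenyl]-2-[2-bromo-5-(3-methylbut-2-en-1-yl)-4-(pivaloyloxy)phenyl]-5-methylhexa-2,4-dien-1-one | CC(C)=CCc1cc(/C(C(=O)c2ccc(O[Si](C(C)C)(C(C)C)C(C)C)cc2O[Si](C(C)C)(C(C)C)C(C)C)=C\C=C(C)C)c(Br)cc1OC(=O)C(C)(C)C | intermediate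
15 | (Z)-1-[2,4-bis(triisopropylsilyloxy)phenyl]-2-[2-bromo-5-(3-methylbut-2-en-1-yl)-4-(pivaloyloxy)phenyl]-5-methylhexa-2,4-dien-1-one | CC(C)=CCc1cc(/C(C(=O)c2ccc(O[Si](C(C)C)(C(C)C)C(C)C)cc2O[Si](C(C)C)(C(C)C)C(C)C)=C/C=C(C)C)c(Br)cc1OC(=O)C(C)(C)C | intermediate
16 | 6-[2,4-bis(triisopropylsilyloxy)phenyl]-5-[2-bromo-5-(3-methylbut-2-en-1-yl)-4-(pivaloyloxy)phenyl]-2,2-dimethyl-2H-pyran | CC(C)=CCc1cc(C2=C(c3ccc(O[Si](C(C)C)(C(C)C)C(C)C)cc3O[Si](C(C)C)(C(C)C)C(C)C)OC(C)(C)C=C2)c(Br)cc1OC(=O)C(C)(C)C | intermediate
17 | 5-[2-bromo-5-(3-methylbut-2-en-1-yl)-4-(pivaloyloxy)phenyl]-6-(2,4-dihydroxyphenyl)-2,2-dimethyl-2H-pyran | CC(C)=CCc1cc(C2=C(c3ccc(O)cc3O)OC(C)(C)C=C2)c(Br)cc1OC(=O)C(C)(C)C | intermediate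
18 | ring A pivalate of the target | CC(C)=CCc1cc2c(cc1OC(=O)C(C)(C)C)Oc1cc(O)ccc1C1=C2C=CC(C)(C)O1 | intermediate
19 | target | CC(C)=CCc1cc2c(cc1O)Oc1cc(O)ccc1C1=C2C=CC(C)(C)O1 | target

## Step count and risks

Total step count: 12. Longest linear sequence: 9 steps (steps 1–3 and 7–12 from 3-bromophenol; the ring B branch, steps 4–6 and 7–12, is equally long).

**Step 8 (key step).** Three things could go wrong.
- The activated aldehyde could be diverted into a carbonyl–ene or Prins reaction at the prenyl alkene of ring A, whose nucleophilicity is not far below that of the alkyne.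
- Silver π-activation could trigger 5-endo attack of the ortho silyloxy oxygen with loss of silicon.
- The hindered diaryl alkyne could react so slowly that prenal oligomerises first.

The fallback sets out from 11 and returns at 16, and uses known carbonyl chemistry in place of the metathesis. Hydration of the alkyne with (Ph3P)AuNTf2 in wet 1,4-dioxane should place the oxygen on C10, for the same electronic reason that governs step 8, and give the deoxybenzoin 4-{2-[2,4-bis(triisopropylsilyloxy)phenyl]-2-oxoethyl}-5-bromo-2-(3-methylbut-2-en-1-yl)phenyl pivalate F1. Its lithium enolate (LiN(SiMe3)2, THF, −78 °C) should add to the carbonyl group of 12 to give the β-hydroxy ketone F2 as a mixture of racemic diastereomers. Catalytic camphorsulfonic acid in toluene should ionise the allylic alcohol of F2, so that the ketone oxygen closes onto C2' directly or water is lost to the dienone, which closes as in step 9. Either path gives 16.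

**Step 2.** The phenoxide may alkylate on oxygen, at the carbon between OH and Br, or twice, and the two halogens lower the nucleophilicity of the ring carbons, so conversion to the C-prenyl product may be poor.

The fallback sets out from 2 and returns at 4, building the side chain through an ortho-quinone methide whose position is fixed by a formyl group.
- Magnesium-mediated ortho-formylation (MgCl2, Et3N, paraformaldehyde, MeCN, reflux) should give 4-bromo-2-hydroxy-5-iodobenzaldehyde F3.
- NaBH4 in methanol should reduce it to 5-bromo-2-(hydroxymethyl)-4-iodophenol F4.
- Selective carbonate formation at the more acidic phenol (Boc2O, iPr2NEt, CH2Cl2, 0 °C) should give 5-bromo-2-(hydroxymethyl)-4-iodophenyl tert-butyl carbonate F5.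
- Excess 2-methylprop-1-enylmagnesium bromide (THF, −78 °C to rt) should deprotonate the benzylic alcohol, whereupon the carbonate migrates and is expelled to form the ortho-quinone methide. Conjugate addition of the alkenyl Grignard reagent then gives 4.

**Step 9.** The equilibrium among E-dienone, Z-dienone and monocyclic pyran may not lie far enough on the pyran side. The acid may also hydrate the enol ether, protonate the prenyl alkene or loosen a silyl ether before isomerisation is complete.

The fallback sets out from 14 and returns at 18, closing ring C before ring D so that the pyran forms only in the tricycle, where it is the stable valence isomer. Buffered TBAF (AcOH, THF, 0 °C) should give (E)-2-[2-bromo-5-(3-methylbut-2-en-1-yl)-4-(pivaloyloxy)phenyl]-1-(2,4-dihydroxyphenyl)-5-methylhexa-2,4-dien-1-one F6. Ullmann closure under the conditions of step 11 should give the 11-(3-methylbut-2-en-1-ylidene)dibenzo[b,f]oxepin-10(11H)-one pivalate F7; any oxa-Michael adduct of the ortho phenoxide should revert under the basic conditions. Heating F7 in toluene with a trace of acid should equilibrate the exocyclic alkene and drain it by oxa-6π closure into 18.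

**Step 11.** Oxidative addition at the C–Br bond, which sits ortho to a tetrasubstituted alkene, may be slow. The para phenoxide of ring B could then arylate intermolecularly, bromine could be lost reductively, or the pyran could open during prolonged heating in base.

The fallback sets out from 16 and returns at 18, reversing the polarity of the ring A carbon so that the ether bond forms oxidatively at room temperature.
- Miyaura borylation (B2pin2, Pd(dppf)Cl2, KOAc, 1,4-dioxane, 80 °C) should give the pinacol boronate F8.
- Buffered TBAF should free the two phenols to give the bisphenol boronate F9.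
- Intramolecular Chan–Lam coupling (Cu(OAc)2, pyridine, 4 Å molecular sieves, air, CH2Cl2, rt) should close ring C to 18.

## Further compounds

F1 | step 8 | 4-{2-[2,4-bis(triisopropylsilyloxy)phenyl]-2-oxoethyl}-5-bromo-2-(3-methylbut-2-en-1-yl)phenyl pivalate | CC(C)=CCc1cc(CC(=O)c2ccc(O[Si](C(C)C)(C(C)C)C(C)C)cc2O[Si](C(C)C)(C(C)C)C(C)C)c(Br)cc1OC(=O)C(C)(C)C
F2 | step 8 | 4-{1-[2,4-bis(triisopropylsilyloxy)phenyl]-3-hydroxy-5-methyl-1-oxohex-4-en-2-yl}-5-bromo-2-(3-methylbut-2-en-1-yl)phenyl pivalate (racemic diastereomers) | CC(C)=CCc1cc(C(C(O)C=C(C)C)C(=O)c2ccc(O[Si](C(C)C)(C(C)C)C(C)C)cc2O[Si](C(C)C)(C(C)C)C(C)C)c(Br)cc1OC(=O)C(C)(C)C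
F3 | step 2 | 4-bromo-2-hydroxy-5-iodobenzaldehyde | O=Cc1cc(I)c(Br)cc1O
F4 | step 2 | 5-bromo-2-(hydroxymethyl)-4-iodophenol | OCc1cc(I)c(Br)cc1O
F5 | step 2 | 5-bromo-2-(hydroxymethyl)-4-iodophenyl tert-butyl carbonate | OCc1cc(I)c(Br)cc1OC(=O)OC(C)(C)C
F6 | step 9 | (E)-2-[2-bromo-5-(3-methylbut-2-en-1-yl)-4-(pivaloyloxy)phenyl]-1-(2,4-dihydroxyphenyl)-5-methylhexa-2,4-dien-1-one | CC(C)=CCc1cc(/C(C(=O)c2ccc(O)cc2O)=C\C=C(C)C)c(Br)cc1OC(=O)C(C)(C)C
F7 | step 9 | 3-hydroxy-11-(3-methylbut-2-en-1-ylidene)-8-(3-methylbut-2-en-1-yl)-10-oxo-10,11-dihydrodibenzo[b,f]oxepin-7-yl pivalate (E/Z mixture; locants follow the SMILES) | CC(C)=CCc1cc2c(cc1OC(=O)C(C)(C)C)Oc1cc(O)ccc1C(=O)C2=CC=C(C)C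
F8 | step 11 | 4-{6-[2,4-bis(triisopropylsilyloxy)phenyl]-2,2-dimethyl-2H-pyran-5-yl}-2-(3-methylbut-2-en-1-yl)-5-(4,4,5,5-tetramethyl-1,3,2-dioxaborolan-2-yl)phenyl pivalate | CC(C)=CCc1cc(C2=C(c3ccc(O[Si](C(C)C)(C(C)C)C(C)C)cc3O[Si](C(C)C)(C(C)C)C(C)C)OC(C)(C)C=C2)c(B2OC(C)(C)C(C)(C)O2)cc1OC(=O)C(C)(C)C
F9 | step 11 | 4-[6-(2,4-dihydroxyphenyl)-2,2-dimethyl-2H-pyran-5-yl]-2-(3-methylbut-2-en-1-yl)-5-(4,4,5,5-tetramethyl-1,3,2-dioxaborolan-2-yl)phenyl pivalate | CC(C)=CCc1cc(C2=C(c3ccc(O)cc3O)OC(C)(C)C=C2)c(B2OC(C)(C)C(C)(C)O2)cc1OC(=O)C(C)(C)C
A1 | alternative 1 | 3,6-dimethoxy-9-methylene-9H-xanthene | C=C1c2ccc(OC)cc2Oc2cc(OC)ccc12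
A2 | alternative 1 | 3,7-dimethoxydibenzo[b,f]oxepin-10(11H)-one | COc1ccc2c(c1)Oc1cc(OC)ccc1C(=O)C2
A3 | alternative 2 | 1-[2-hydroxy-4-(methoxymethoxy)-5-(3-methylbut-2-en-1-yl)phenyl]-4-methylpent-3-en-2-one | CC(C)=CCc1cc(CC(=O)C=C(C)C)c(O)cc1OCOC
A4 | alternative 2 | methyl 2-fluoro-4-(methoxymethoxy)benzoate | COCOc1ccc(C(=O)OC)c(F)c1
A5 | alternative 2 | oxepine-fused 2,2-dimethyl-2,3-dihydro-4H-pyran-4-one bis(methoxymethyl) ether | CC(C)=CCc1cc2c(cc1OCOC)Oc1cc(OCOC)ccc1C1=C2C(=O)CC(C)(C)O1
A6 | alternative 3 | 11-(3-methylbut-2-en-1-yl)dibenzo[b,f]oxepin-10(11H)-one dipivalate carrying the ring A prenyl group | CC(C)=CCc1cc2c(cc1OC(=O)C(C)(C)C)Oc1cc(OC(=O)C(C)(C)C)ccc1C(=O)C2CC=C(C)C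
A7 | alternative 3 | dipivalate of the target | CC(C)=CCc1cc2c(cc1OC(=O)C(C)(C)C)Oc1cc(OC(=O)C(C)(C)C)ccc1C1=C2C=CC(C)(C)O1
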